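**Plan**
1. Retrosynthesis: the butenolide is cut off first (bond from the side-chain CH2 to the lactone α-carbon) and the isopropenyl group is traced back to an acetyl group; next the hydrogens on C4 and C2 are traced back to an allylic C4–O bond; last, the two ring bonds C1–C8 and C4–C5 of the carbocycle are cut together.
2. Enabling feature (locants of the 6-oxabicyclo[3.2.1]octan-7-one core): the carbocycle C1–C2–C3–C4–C5–C8 carries the lactone carbonyl C7 on its quaternary C1, and C7–C1–C2(Me)–C3–C4 is the carbon chain of a 3,4-disubstituted 2-pyrone. A dearomatizing Diels–Alder reaction of that pyrone with a C5=C8 enone therefore builds the ring and both quaternary carbons at once.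
3. Forward order: pyrone plus (Z)-2-alkoxy enone give a 2-oxabicyclo[2.2.2]octene (carbocycle closed); the lactone then migrates from the C4 oxygen to the tertiary C5 oxygen (the γ-lactone of the target); the former pyrone oxygen leaves as an allylic formate; the butenolide ring is made last.
4. Stereochemistry: absolute configuration from a chiral copper catalyst in the cycloaddition; C1/C5/C8 relative configuration from the endo rule and the Z alkene; C2 from a palladium hydride delivered anti to the departing C4 oxygen.

Key step: step 5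

Remark: the compounds marked as starting materials in the list are taken as commercial. The induction in step 5 is rationalised by the square-planar chelate model of bis(oxazoline) copper complexes; the ligand enantiomer that gives 10 would be chosen by trial.

Step 1
Reactants: 1 methyl 4-chlorobutanoate; 2 4,4-dimethoxybutan-2-one
Product: 3 methyl 2-(2-chloroethyl)-3-hydroxy-5,5-dimethoxy-3-methylpentanoate (mixture of diastereomers)
Conditions: LiN(iPr)2, THF, −78 °C; then 2, −78 °C; AcOH quench at −78 °C
Reagents that add atoms: none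
Why: Directed aldol addition of a preformed lithium ester enolate to a methyl ketone, in which the cold acidic quench is meant to forestall both 3-exo ring closure of the γ-chloro enolate and O-alkylation by the aldolate, and in which the new stereocentres do not matter because both become sp2 in step 2.

Step 2
Reactants: 3 methyl 2-(2-chloroethyl)-3-hydroxy-5,5-dimethoxy-3-methylpentanoate
Product: 4 3-(2-chloroethyl)-4-methyl-2H-pyran-2-one
Conditions: TsOH·H2O (0.2 equiv), toluene, reflux with distillative removal of MeOH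
Reagents that add atoms: none
Why: Acid-catalysed dehydration, acetal ionisation and lactonisation onto the unmasked aldehyde carbon with loss of methanol is the classical route from acetylacetaldehyde acetal adducts to 4-methyl-2-pyrones, the E and Z enoates converging under the acidic conditions.

Step 3
Reactants: 5 dimethyl (1-diazo-2-oxopropyl)phosphonate; 6 (4-methoxyphenyl)methanol
Product: 7 dimethyl {1-[(4-methoxybenzyl)oxy]-2-oxopropyl}phosphonate (racemic)
Conditions: Rh2(OAc)4 (1 mol %), benzene, 80 °C
Reagents that add atoms: none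
Why: Rhodium-carbenoid O–H insertion of an α-diazo-β-ketophosphonate into an alcohol is an established way to α-alkoxy phosphonates.

Step 4
Reactants: 7 dimethyl {1-[(4-methoxybenzyl)oxy]-2-oxopropyl}phosphonate; 8 methyl 4-oxobutanoate
Product: 9 methyl (4Z)-5-[(4-methoxybenzyl)oxy]-6-oxohept-4-enoate
Conditions: NaH, THF, 0 °C; then 8, 0 °C → rt
Reagents that add atoms: none
Why: Horner–Wadsworth–Emmons olefination of an α-alkoxy-β-ketophosphonate, which should favour the isomer with the β-substituent trans to the acetyl group (the Z enol ether needed), the minor isomer being removed by chromatography.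

Step 5
Reactants: 4 3-(2-chloroethyl)-4-methyl-2H-pyran-2-one; 9 methyl (4Z)-5-[(4-methoxybenzyl)oxy]-6-oxohept-4-enoate
Product: 10 methyl 3-{7-acetyl-4-(2-chloroethyl)-7-[(4-methoxybenzyl)oxy]-5-methyl-3-oxo-2-oxabicyclo[2.2.2]oct-5-en-8-yl}propanoate (endo-acetyl adduct: acetyl syn to the C5=C6 bridge; ether oxygen and propanoate chain syn to the lactone bridge; single enantiomer as drawn in the compound list)
Conditions: [Cu(tBu-box)](SbF6)2 (10 mol %; ligand = 2,2'-(propane-2,2-diyl)bis(4-tert-butyl-4,5-dihydro-1,3-oxazole) of the handedness that delivers 10 as drawn), 4 Å MS, CH2Cl2, −20 °C → rt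
Reagents that add atoms: none
Why: Proposed new method: chelation of the ketone and ether oxygens of 9 to the cationic divalent copper centre should cancel the donor effect of the ether oxygen and make the β-carbon strongly electrophilic, so that the nucleophilic C-3 of pyrone 4 bonds to it while pyrone C-6 bonds to the oxygen-bearing carbon in a concerted but asynchronous, suprafacial [4+2] addition that dearomatizes the pyrone; the closest known reaction types are the thermal or Lewis-acid-promoted Diels–Alder reactions of 2-pyrones with enones and the bis(oxazoline)–copper-catalysed Diels–Alder reactions of chelating dienophiles, which have not been shown together on an alkyl 2-pyrone. The six-membered carbocycle (core C1–C2–C3–C4–C5–C8) is closed by this intermolecular endo [4+2] mode, both ring bonds C1–C8 and C4–C5 being made in the one step, and the old pyrone lactone is left as the two-atom bridge of a 2-oxabicyclo[2.2.2]octene. Four stereocentres arise: the two bridgeheads are fixed relative to each other by addition across one face of the flat pyrone, the oxygen-bearing carbon and its CH neighbour keep the Z geometry of 9 (ether oxygen cis to the propanoate chain), the endo rule puts the acetyl group under the pyrone C-4/C-5 π bond and therefore the ether oxygen on the side of the lactone bridge, and the absolute sense comes from the ligand, whose tert-butyl group has to cover the Si face of the chelated oxygen-bearing alkene carbon so that the pyrone adds to its Re face. The regioselectivity needed is secured twice in the substrates, by polarity (pyrone C-3 is the most nucleophilic ring carbon, the enone β-carbon the most electrophilic one) and by sterics (the other orientation would have to join two fully substituted carbons), and loss of CO2 from the adduct is avoided because catalysis allows a low temperature.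

Step 6
Reactants: 10 methyl 3-{7-acetyl-4-(2-chloroethyl)-7-[(4-methoxybenzyl)oxy]-5-methyl-3-oxo-2-oxabicyclo[2.2.2]oct-5-en-8-yl}propanoate
Product: 11 methyl 3-[7-acetyl-4-(2-chloroethyl)-7-hydroxy-5-methyl-3-oxo-2-oxabicyclo[2.2.2]oct-5-en-8-yl]propanoate (configuration unchanged)
Conditions: DDQ (1.3 equiv), CH2Cl2/pH 7 buffer, 0 °C
Reagents that add atoms: none
Why: Oxidative cleavage of a 4-methoxybenzyl ether by DDQ under buffered, neutral conditions should free the tertiary alcohol without touching the alkyl chloride, the esters or the strained lactone.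

Step 7
Reactants: 11 methyl 3-[7-acetyl-4-(2-chloroethyl)-7-hydroxy-5-methyl-3-oxo-2-oxabicyclo[2.2.2]oct-5-en-8-yl]propanoate
Product: 13 methyl 3-[5-acetyl-1-(2-chloroethyl)-4-(formyloxy)-2-methyl-7-oxo-6-oxabicyclo[3.2.1]oct-2-en-8-yl]propanoate (formate cis to the ring oxygen O6; propanoate chain syn to the lactone bridge), via hydroxy lactone 12 (not isolated)
Conditions: DBU (0.1 equiv), CH2Cl2, 0 °C; then HCO2H, DCC, DMAP (cat.), 0 °C
Reagents that add atoms: formic acid, O=CO
Why: Base-catalysed intramolecular transesterification moves the acyl group from the secondary allylic oxygen to the cis tertiary oxygen, trading the boat-locked bicyclo[2.2.2] lactone for the 6-oxabicyclo[3.2.1] γ-lactone of the target, and Steglich formylation traps the freed allylic alcohol at once, which pulls the equilibrium over and shortens the life of the β-hydroxy ketone.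

Step 8
Reactants: 13 methyl 3-[5-acetyl-1-(2-chloroethyl)-4-(formyloxy)-2-methyl-7-oxo-6-oxabicyclo[3.2.1]oct-2-en-8-yl]propanoate
Product: 14 methyl 3-[(1R,2R,5S,8R)-5-acetyl-1-(2-chloroethyl)-2-methyl-7-oxo-6-oxabicyclo[3.2.1]oct-3-en-8-yl]propanoate
Conditions: Pd(OAc)2 (5 mol %), PBu3 (5 mol %), dioxane, rt (warmed to 40 °C only if needed), stopped at full conversion
Reagents that add atoms: none
Why: Palladium-catalysed hydrogenolysis of an allylic formate (Tsuji–Trost-type reduction), in which zerovalent palladium ionises anti to the formate, that is from the open face next to the one-carbon bridge C8, and the palladium hydride formed by loss of CO2 is delivered on that same face to the more substituted allyl terminus, which sets C2 with its methyl group on the side of the lactone bridge and leaves a C3=C4 double bond.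

Step 9
Reactants: 14 methyl 3-[(1R,2R,5S,8R)-5-acetyl-1-(2-chloroethyl)-2-methyl-7-oxo-6-oxabicyclo[3.2.1]oct-3-en-8-yl]propanoate
Product: 15 methyl 3-[(1R,2R,5S,8R)-5-acetyl-1-(2-chloroethyl)-2-methyl-7-oxo-6-oxabicyclo[3.2.1]octan-8-yl]propanoate
Conditions: H2 (1 atm), Rh/Al2O3 (5 wt % rhodium on alumina), EtOAc, rt
Reagents that add atoms: none
Why: Heterogeneous hydrogenation of the cis-disubstituted ring alkene creates no stereocentre, and rhodium on alumina is chosen over palladium because the lactone C5–O6 bond of 14 is allylic and should not be hydrogenolysed, while the ketone, the esters and the primary alkyl chloride stay untouched.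

Step 10
Reactants: 15 methyl 3-[(1R,2R,5S,8R)-5-acetyl-1-(2-chloroethyl)-2-methyl-7-oxo-6-oxabicyclo[3.2.1]octan-8-yl]propanoate
Product: 16 methyl 3-[(1R,2R,5S,8R)-1-(2-chloroethyl)-2-methyl-7-oxo-5-(prop-1-en-2-yl)-6-oxabicyclo[3.2.1]octan-8-yl]propanoate
Conditions: Zn, CH2Br2, TiCl4, THF/CH2Cl2, 0 °C → rt
Reagents that add atoms: dibromomethane, BrCBr
Why: Takai–Lombardo methylenation is non-basic and selective for ketones over esters and lactones, so the hindered, enolisable α-acyloxy methyl ketone should be turned into the isopropenyl group without acyl migration.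

Step 11
Reactants: 16 methyl 3-[(1R,2R,5S,8R)-1-(2-chloroethyl)-2-methyl-7-oxo-5-(prop-1-en-2-yl)-6-oxabicyclo[3.2.1]octan-8-yl]propanoate
Product: 17 methyl 3-[(1R,2R,5S,8R)-1-(2-iodoethyl)-2-methyl-7-oxo-5-(prop-1-en-2-yl)-6-oxabicyclo[3.2.1]octan-8-yl]propanoate
Conditions: NaI, acetone, reflux
Reagents that add atoms: sodium iodide, [Na+].[I-]
Why: Finkelstein halide exchange at an unhindered primary carbon, driven by precipitation of NaCl from acetone.

Step 12
Reactants: 18 3-bromodihydrofuran-2(3H)-one; 19 benzenethiol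
Product: 20 3-(phenylsulfanyl)dihydrofuran-2(3H)-one (racemic)
Conditions: Et3N, CH2Cl2, 0 °C → rt
Reagents that add atoms: none
Why: SN2 displacement of an α-bromo lactone by thiolate gives the α-sulfenyl lactone that serves as a butenolide α-anion equivalent.

Step 13
Reactants: 17 methyl 3-[(1R,2R,5S,8R)-1-(2-iodoethyl)-2-methyl-7-oxo-5-(prop-1-en-2-yl)-6-oxabicyclo[3.2.1]octan-8-yl]propanoate; 20 3-(phenylsulfanyl)dihydrofuran-2(3H)-one
Product: 21 methyl 3-[(1R,2R,5S,8R)-2-methyl-7-oxo-1-{2-[2-oxo-3-(phenylsulfanyl)oxolan-3-yl]ethyl}-5-(prop-1-en-2-yl)-6-oxabicyclo[3.2.1]octan-8-yl]propanoate (both epimers at the sulfur-bearing carbon)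
Conditions: LiN(SiMe3)2, THF, −78 °C; then 17, HMPA, −78 °C → rt
Reagents that add atoms: none
Why: Alkylation of the sulfur-stabilised lactone enolate with a primary iodide is the standard first half of the sulfenylation–dehydrosulfenylation route to α-alkyl butenolides, and the new quaternary centre is destroyed in step 14 so its configuration does not matter.

Step 14
Reactants: 21 methyl 3-[(1R,2R,5S,8R)-2-methyl-7-oxo-1-{2-[2-oxo-3-(phenylsulfanyl)oxolan-3-yl]ethyl}-5-(prop-1-en-2-yl)-6-oxabicyclo[3.2.1]octan-8-yl]propanoate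
Product: 23 methyl 3-[(1R,2R,5S,8R)-2-methyl-7-oxo-1-[2-(2-oxo-2,5-dihydrofuran-3-yl)ethyl]-5-(prop-1-en-2-yl)-6-oxabicyclo[3.2.1]octan-8-yl]propanoate (CNP0209666.1), via sulfoxide 22 (not isolated)
Conditions: mCPBA (1.0 equiv), CH2Cl2, −78 °C; then toluene, CaCO3, 110 °C
Reagents that add atoms: none
Why: Chemoselective S-oxidation at low temperature followed by thermal syn-elimination of the sulfoxide, which is known to go into the ring, should give the endocyclic α-alkyl butenolide while the isopropenyl group survives.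

**Compound list**
1 | methyl 4-chlorobutanoate | COC(=O)CCCCl | starting material
2 | 4,4-dimethoxybutan-2-one | CC(=O)CC(OC)OC | starting material
3 | methyl 2-(2-chloroethyl)-3-hydroxy-5,5-dimethoxy-3-methylpentanoate (diastereomer mixture) | COC(=O)C(CCCl)C(C)(O)CC(OC)OC | intermediate
4 | 3-(2-chloroethyl)-4-methyl-2H-pyran-2-one | O=C1OC=CC(C)=C1CCCl | intermediate
5 | dimethyl (1-diazo-2-oxopropyl)phosphonate | COP(=O)(OC)C(=[N+]=[N-])C(C)=O | starting material
6 | (4-methoxyphenyl)methanol | COc1ccc(CO)cc1 | starting material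
7 | dimethyl {1-[(4-methoxybenzyl)oxy]-2-oxopropyl}phosphonate (racemic) | COP(=O)(OC)C(OCc1ccc(OC)cc1)C(C)=O | intermediate
8 | methyl 4-oxobutanoate | COC(=O)CCC=O | starting material
9 | methyl (4Z)-5-[(4-methoxybenzyl)oxy]-6-oxohept-4-enoate | CC(=O)/C(OCc1ccc(OC)cc1)=C/CCC(=O)OC | intermediate
10 | methyl 3-{7-acetyl-4-(2-chloroethyl)-7-[(4-methoxybenzyl)oxy]-5-methyl-3-oxo-2-oxabicyclo[2.2.2]oct-5-en-8-yl}propanoate (endo-acetyl adduct) | CC(=O)[C@]1(OCc3ccc(OC)cc3)[C@@H]2C=C(C)[C@@](CCCl)(C(=O)O2)[C@H]1CCC(=O)OC | intermediate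
11 | methyl 3-[7-acetyl-4-(2-chloroethyl)-7-hydroxy-5-methyl-3-oxo-2-oxabicyclo[2.2.2]oct-5-en-8-yl]propanoate | CC(=O)[C@]1(O)[C@@H]2C=C(C)[C@@](CCCl)(C(=O)O2)[C@H]1CCC(=O)OC | intermediate
12 | methyl 3-[5-acetyl-1-(2-chloroethyl)-4-hydroxy-2-methyl-7-oxo-6-oxabicyclo[3.2.1]oct-2-en-8-yl]propanoate (hydroxyl cis to O6) | CC(=O)[C@@]12[C@@H](O)C=C(C)[C@@](CCCl)(C(=O)O1)[C@H]2CCC(=O)OC | intermediate
13 | methyl 3-[5-acetyl-1-(2-chloroethyl)-4-(formyloxy)-2-methyl-7-oxo-6-oxabicyclo[3.2.1]oct-2-en-8-yl]propanoate | CC(=O)[C@@]12[C@@H](OC=O)C=C(C)[C@@](CCCl)(C(=O)O1)[C@H]2CCC(=O)OC | intermediate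
14 | methyl 3-[(1R,2R,5S,8R)-5-acetyl-1-(2-chloroethyl)-2-methyl-7-oxo-6-oxabicyclo[3.2.1]oct-3-en-8-yl]propanoate | CC(=O)[C@@]12C=C[C@@H](C)[C@@](CCCl)(C(=O)O1)[C@H]2CCC(=O)OC | intermediate
15 | methyl 3-[(1R,2R,5S,8R)-5-acetyl-1-(2-chloroethyl)-2-methyl-7-oxo-6-oxabicyclo[3.2.1]octan-8-yl]propanoate | CC(=O)[C@@]12CC[C@@H](C)[C@@](CCCl)(C(=O)O1)[C@H]2CCC(=O)OC | intermediate
16 | methyl 3-[(1R,2R,5S,8R)-1-(2-chloroethyl)-2-methyl-7-oxo-5-(prop-1-en-2-yl)-6-oxabicyclo[3.2.1]octan-8-yl]propanoate | C=C(C)[C@@]12CC[C@@H](C)[C@@](CCCl)(C(=O)O1)[C@H]2CCC(=O)OC | intermediate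
17 | methyl 3-[(1R,2R,5S,8R)-1-(2-iodoethyl)-2-methyl-7-oxo-5-(prop-1-en-2-yl)-6-oxabicyclo[3.2.1]octan-8-yl]propanoate | C=C(C)[C@@]12CC[C@@H](C)[C@@](CCI)(C(=O)O1)[C@H]2CCC(=O)OC | intermediate
18 | 3-bromodihydrofuran-2(3H)-one | O=C1OCCC1Br | starting material
19 | benzenethiol | Sc1ccccc1 | starting material
20 | 3-(phenylsulfanyl)dihydrofuran-2(3H)-one (racemic) | O=C1OCCC1Sc1ccccc1 | intermediate
21 | methyl 3-[(1R,2R,5S,8R)-2-methyl-7-oxo-1-{2-[2-oxo-3-(phenylsulfanyl)oxolan-3-yl]ethyl}-5-(prop-1-en-2-yl)-6-oxabicyclo[3.2.1]octan-8-yl]propanoate (epimer mixture at the sulfur-bearing carbon) | C=C(C)[C@@]12CC[C@@H](C)[C@@](CCC3(Sc4ccccc4)CCOC3=O)(C(=O)O1)[C@H]2CCC(=O)OC | intermediate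
22 | the S-oxide of 21 (sulfoxide, diastereomer mixture) | C=C(C)[C@@]12CC[C@@H](C)[C@@](CCC3(S(=O)c4ccccc4)CCOC3=O)(C(=O)O1)[C@H]2CCC(=O)OC | intermediate
23 | methyl 3-[(1R,2R,5S,8R)-2-methyl-7-oxo-1-[2-(2-oxo-2,5-dihydrofuran-3-yl)ethyl]-5-(prop-1-en-2-yl)-6-oxabicyclo[3.2.1]octan-8-yl]propanoate | C=C(C)[C@@]12CC[C@@H](C)[C@@](CCC3=CCOC3=O)(C(=O)O1)[C@H]2CCC(=O)OC | target

**Step count**
Total: 14 steps. Longest linear sequence: 11 steps (steps 1, 2, 5, 6, 7, 8, 9, 10, 11, 13, 14).

**Steps most likely to fail**

Step 5. The catalysed cycloaddition may fail through poor facial selectivity, through Friedel–Crafts-type conjugate attack by pyrone C-5 that cannot close the ring, through ionisation of the 4-methoxybenzyl enol ether on the Lewis acid, or simply through low reactivity of the two hindered partners. The fallback sets out from 4 and 9 and replaces catalytic enantiocontrol by a resolution. The two would be combined under ZnBr2 activation at 12 kbar in CH2Cl2 to give the racemic endo-acetyl adduct F1. DDQ as in step 6 would then give the racemic tertiary alcohol F2. Catalytic DBU as in the first half of step 7 would convert this into the racemic hydroxy lactone F3. Esterification with (S)-2-methoxy-2-phenylacetic acid (DCC, DMAP) would give two diastereomers to be separated by chromatography. One is the ester of 12 with that acid, (S)-2-methoxy-2-phenylacetate F4. The other is the corresponding ester of the enantiomer of 12, diastereomeric (S)-2-methoxy-2-phenylacetate F5. Ester F4, treated with Pd(OAc)2, PBu3, HCO2H and Et3N in dioxane, should undergo the same anti ionisation and hydride delivery as the formate and come back to the route at 14.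

Step 7. The transient β-alkoxide next to the ketone may undergo retro-aldol cleavage of the C4–C5 bond, or the lactone equilibrium may not move far enough before formylation. The fallback sets out from 11 and avoids any alkoxide. Acid-catalysed methanolysis (HCl in MeOH, 0 °C) would open the strained lactone to the diol diester methyl 5-acetyl-1-(2-chloroethyl)-4,5-dihydroxy-6-(3-methoxy-3-oxopropyl)-2-methylcyclohex-2-ene-1-carboxylate F6. Steglich formylation of the secondary allylic hydroxyl would give methyl 5-acetyl-1-(2-chloroethyl)-4-(formyloxy)-5-hydroxy-6-(3-methoxy-3-oxopropyl)-2-methylcyclohex-2-ene-1-carboxylate F7. The conditions of step 8 would then give methyl 5-acetyl-1-(2-chloroethyl)-5-hydroxy-6-(3-methoxy-3-oxopropyl)-2-methylcyclohex-3-ene-1-carboxylate F8. Acid-catalysed lactonisation of the cis tertiary hydroxyl onto the ring ester (TsOH, toluene, 80 °C) would come back to the route at 14.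

Step 8. Ionisation of the hindered formate may be slow, the hydride may be delivered to C4 instead of C2 so that control of the C2 configuration is lost, or β-hydride elimination may give a diene. In addition, the newly allylic lactone C5–O6 bond of the product may itself ionise on zerovalent palladium and transpose. The fallback sets out from hydroxy lactone 12, isolated by leaving out the formylation in step 7, and uses no π-allyl chemistry. Hydrogenation over Pd/C (palladium on carbon) in EtOAc from the open face next to the one-carbon bridge would give the saturated hydroxy lactone methyl 3-[5-acetyl-1-(2-chloroethyl)-4-hydroxy-2-methyl-7-oxo-6-oxabicyclo[3.2.1]octan-8-yl]propanoate F9. 1,1'-Thiocarbonyldiimidazole would convert this alcohol into its O-(imidazole-1-carbothioate) F10. Barton–McCombie deoxygenation (Bu3SnH, AIBN, toluene, 80 °C) would remove the C4 oxygen and come back to the route at 15.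

**Further compounds**
F1 | step 5 | racemic endo-acetyl adduct (1:1 mixture of 10 and its enantiomer) | CC(=O)[C@]1(OCc3ccc(OC)cc3)[C@@H]2C=C(C)[C@@](CCCl)(C(=O)O2)[C@H]1CCC(=O)OC.CC(=O)[C@@]1(OCc3ccc(OC)cc3)[C@H]2C=C(C)[C@](CCCl)(C(=O)O2)[C@@H]1CCC(=O)OC
F2 | step 5 | racemic tertiary alcohol (1:1 mixture of 11 and its enantiomer) | CC(=O)[C@]1(O)[C@@H]2C=C(C)[C@@](CCCl)(C(=O)O2)[C@H]1CCC(=O)OC.CC(=O)[C@@]1(O)[C@H]2C=C(C)[C@](CCCl)(C(=O)O2)[C@@H]1CCC(=O)OC
F3 | step 5 | racemic hydroxy lactone (1:1 mixture of 12 and its enantiomer) | CC(=O)[C@@]12[C@@H](O)C=C(C)[C@@](CCCl)(C(=O)O1)[C@H]2CCC(=O)OC.CC(=O)[C@]12[C@H](O)C=C(C)[C@](CCCl)(C(=O)O1)[C@@H]2CCC(=O)OC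
F4 | step 5 | (S)-2-methoxy-2-phenylacetate of 12 | CC(=O)[C@@]12[C@@H](OC(=O)[C@@H](OC)c3ccccc3)C=C(C)[C@@](CCCl)(C(=O)O1)[C@H]2CCC(=O)OC
F5 | step 5 | (S)-2-methoxy-2-phenylacetate of the enantiomer of 12 | CC(=O)[C@]12[C@H](OC(=O)[C@@H](OC)c3ccccc3)C=C(C)[C@](CCCl)(C(=O)O1)[C@@H]2CCC(=O)OC
F6 | step 7 | methyl 5-acetyl-1-(2-chloroethyl)-4,5-dihydroxy-6-(3-methoxy-3-oxopropyl)-2-methylcyclohex-2-ene-1-carboxylate | CC(=O)[C@]1(O)[C@@H](O)C=C(C)[C@@](CCCl)(C(=O)OC)[C@H]1CCC(=O)OC
F7 | step 7 | methyl 5-acetyl-1-(2-chloroethyl)-4-(formyloxy)-5-hydroxy-6-(3-methoxy-3-oxopropyl)-2-methylcyclohex-2-ene-1-carboxylate | CC(=O)[C@]1(O)[C@@H](OC=O)C=C(C)[C@@](CCCl)(C(=O)OC)[C@H]1CCC(=O)OC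
F8 | step 7 | methyl 5-acetyl-1-(2-chloroethyl)-5-hydroxy-6-(3-methoxy-3-oxopropyl)-2-methylcyclohex-3-ene-1-carboxylate | CC(=O)[C@]1(O)C=C[C@@H](C)[C@@](CCCl)(C(=O)OC)[C@H]1CCC(=O)OC
F9 | step 8 | methyl 3-[5-acetyl-1-(2-chloroethyl)-4-hydroxy-2-methyl-7-oxo-6-oxabicyclo[3.2.1]octan-8-yl]propanoate | CC(=O)[C@@]12[C@@H](O)C[C@@H](C)[C@@](CCCl)(C(=O)O1)[C@H]2CCC(=O)OC
F10 | step 8 | O-(imidazole-1-carbothioate) of F9 | CC(=O)[C@@]12[C@@H](OC(=S)n3ccnc3)C[C@@H](C)[C@@](CCCl)(C(=O)O1)[C@H]2CCC(=O)OC
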